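**Retrosynthetic overview**

- The target is the linear tetramer A–CH2–B–CH2–C–CH2–D: two outer butyrylfilicinic acid rings (A, D) and two inner butyrylphloroglucinol rings (B, C). It has no stereocentre.
- Feature on which the strategy rests: in ring B and in ring C, the ring carbon that carries the central CH2, the C–OH next to it and the following ring carbon, joined through the central CH2, are the chain C1–C7 of heptane-2,6-dione. The remaining C(OH)–CH–C(OH) of each ring is a malonyl unit.
- Key disconnection: four C–C bonds of rings B and C, formed by [3+3] annulation of the bis(silyl enol ether) of heptane-2,6-dione with two molecules of malonyl dichloride. Both arenes are thus built around the bridge.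
- The B–CH2–C hexaphenol is then butyrylated once per ring. Its last two free ring carbons are joined through CH2 to C6 of two molecules of butyrylfilicinic acid, by amine displacement from a bis-Mannich base.
- Ring order: rings B and C together in the key step; rings A and D are attached ready-made, their carbocycle coming from phloroglucinol by acylation and gem-dimethylation.

Key step: step 2

Remark: the enolised polycarbonyl compounds are written as one tautomer each, the target as in the given structure.

**Step 1**
Reactants: 1 heptane-2,6-dione
Product: 2 2,6-bis(trimethylsilyloxy)hepta-1,6-diene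
Conditions: LiN(iPr)2 (2.4 equiv), Me3SiCl (5 equiv) premixed, THF, −78 °C, slow addition of 1; Et3N, pentane, filtration, distillation
Reagents that add atoms: chlorotrimethylsilane, C[Si](C)(C)Cl
Why: Kinetic silyl enol ether formation: LiN(iPr)2 deprotonates each less hindered CH3 group and, with Me3SiCl already present (internal quench), each lithium enolate should be silylated on oxygen before it can add to the 1,5-related ketone in an intramolecular aldol reaction; no stereocentre is formed.

**Step 2**
Reactants: 2 2,6-bis(trimethylsilyloxy)hepta-1,6-diene; 3 malonyl dichloride (2.5 equiv)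
Product: 6 2,2'-methylenebis(benzene-1,3,5-triol), via bis-pyrone 4 (not isolated), via tetraoxo diester 5 (not isolated)
Conditions: 2 added to 3, Et2O, −78 °C to rt; evaporation; then Mg(OMe)2, MeOH, reflux; then NaOMe, diglyme, MeOH distilled off, 160–180 °C; aq. HCl, under N2
Reagents that add atoms: none
Why: Each terminal enol-ether carbon of 2 attacks one acyl chloride group of 3 with loss of Me3SiCl (acylation of a silyl enol ether), and the 3,5-dioxoacyl chloride so formed is expected to close through the enol oxygen to the 4-hydroxy-2-pyrone rings of 4, any portion that closes directly through carbon being product already. Mg(OMe)2 then opens both lactones to the bis(β,δ-diketo ester) 5, and NaOMe at high temperature makes the CH2 carbons C6 and C8 of 5 (the former C3 and C5 of 1) attack the ester carbonyls C1 and C13, which completes the four new C–C bonds of rings B and C. The closest known reaction types are the Effenberger pyrone synthesis from silyl enol ethers and malonyl dichloride, and the methanolysis–Claisen recyclisation of triacetic acid lactone to phloroglucinol. Ring B and ring C are each closed by a 6-exo-trig Claisen (Dieckmann-type) C-acylation, followed by loss of methanol and tautomerisation of the cyclohexane-1,3,5-trione to the arene; no stereocentre is formed. The step needs Claisen closure onto the ester to be faster than aldol attack of one diketone unit on the 1,5-related ketone of the other and faster than retro-Claisen cleavage; both β-diketone units are held as magnesium or sodium enolates, so the ester is the only electrophile left, and aromatisation makes the closure irreversible. The order in which the two α-carbons of a ketone are acylated does not matter, since either order gives the same 2-substituted phloroglucinol ring.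

**Step 3**
Reactants: 6 2,2'-methylenebis(benzene-1,3,5-triol); 7 butanenitrile (2.2 equiv)
Product: 9 1-{3-[(3-butanoyl-2,4,6-trihydroxyphenyl)methyl]-2,4,6-trihydroxyphenyl}butan-1-one, via bis(ketiminium chloride) 8 (not isolated)
Conditions: HCl (g), ZnCl2 (cat.), Et2O–dioxane, 0 °C; then H2O, 100 °C
Reagents that add atoms: water, O
Why: Houben–Hoesch acylation: the nitrilium species attacks one of the two equivalent free carbons of each electron-rich 2-alkylphloroglucinol ring, the ketiminium group formed deactivates that ring against a second acylation, and hydrolysis of the two C=NH2+ groups gives the diketone; no stereocentre is formed.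

**Step 4**
Reactants: 9 1-{3-[(3-butanoyl-2,4,6-trihydroxyphenyl)methyl]-2,4,6-trihydroxyphenyl}butan-1-one
Product: 10 1-[3-({3-butanoyl-5-[(dimethylamino)methyl]-2,4,6-trihydroxyphenyl}methyl)-5-[(dimethylamino)methyl]-2,4,6-trihydroxyphenyl]butan-1-one
Conditions: aq. HCHO (2.2 equiv) and aq. Me2NH (2.4 equiv) premixed, EtOH, 0 °C to rt
Reagents that add atoms: formaldehyde, C=O; dimethylamine, CNC
Why: Phenolic Mannich reaction: the iminium ion from formaldehyde and dimethylamine should substitute the single free, doubly ortho-hydroxylated carbon of each acylphloroglucinol ring, and since no other ring position is open the reaction stops at one aminomethyl group per ring.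

**Step 5**
Reactants: 11 phloroglucinol; 7 butanenitrile
Product: 13 1-(2,4,6-trihydroxyphenyl)butan-1-one, via ketiminium chloride 12 (not isolated)
Conditions: HCl (g), ZnCl2 (cat.), Et2O, 0 °C; then H2O, 100 °C
Reagents that add atoms: water, O
Why: Houben–Hoesch acylation of phloroglucinol, which should stop at the mono-ketone because the ketiminium salt is deactivated and separates from the ether; hydrolysis then gives the aryl ketone.

**Step 6**
Reactants: 13 1-(2,4,6-trihydroxyphenyl)butan-1-one
Product: 14 2-butanoyl-3,5-dihydroxy-4,4-dimethylcyclohexa-2,5-dien-1-one (butyrylfilicinic acid)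
Conditions: NaOMe (3 equiv), MeI (2.2 equiv), MeOH, 0 °C to rt; aq. HCl
Reagents that add atoms: iodomethane, CI
Why: Dearomatising double C-methylation of an acylphloroglucinol (enolate C-alkylation): the phenoxide is methylated at a free ring carbon, and the second methyl group should enter at the same carbon because this gives the stabilised, strongly acidic enolised β-triketone, whose anion is methylated further only slowly with the limited amount of MeI; the quaternary carbon carries two equal methyl groups, so no stereocentre arises.

**Step 7**
Reactants: 10 1-[3-({3-butanoyl-5-[(dimethylamino)methyl]-2,4,6-trihydroxyphenyl}methyl)-5-[(dimethylamino)methyl]-2,4,6-trihydroxyphenyl]butan-1-one; 14 2-butanoyl-3,5-dihydroxy-4,4-dimethylcyclohexa-2,5-dien-1-one (2.5 equiv)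
Product: 15 2-butanoyl-6-{[3-butanoyl-5-({3-butanoyl-5-[(5-butanoyl-2,4-dihydroxy-3,3-dimethyl-6-oxocyclohexa-1,4-dien-1-yl)methyl]-2,4,6-trihydroxyphenyl}methyl)-2,4,6-trihydroxyphenyl]methyl}-3,5-dihydroxy-4,4-dimethylcyclohexa-2,5-dien-1-one (target)
Conditions: 1,4-dioxane, 90 °C, N2 stream; dilute aq. HCl work-up
Reagents that add atoms: none
Why: Thermal Mannich-base exchange (elimination–addition through an ortho-quinone methide): the acidic enol 14 protonates each benzylic amine, loss of Me2NH from the ortho-hydroxybenzylammonium unit should give an ortho-quinone methide on ring B and on ring C, and C6 of 14, its only free ring carbon, adds in a Michael fashion with rearomatisation; 10 has no free ring carbon, so the core cannot condense with itself, and no stereocentre is formed.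

**Compound list**

1 | heptane-2,6-dione | CC(=O)CCCC(C)=O | starting material
2 | 2,6-bis(trimethylsilyloxy)hepta-1,6-diene | C=C(O[Si](C)(C)C)CCCC(=C)O[Si](C)(C)C | intermediate
3 | malonyl dichloride | O=C(Cl)CC(=O)Cl | starting material
4 | 6,6'-(propane-1,3-diyl)bis(4-hydroxy-2H-pyran-2-one) (not isolated) | O=c1cc(O)cc(CCCc2cc(O)cc(=O)o2)o1 | intermediate
5 | dimethyl 3,5,9,11-tetraoxotridecanedioate (not isolated) | COC(=O)CC(=O)CC(=O)CCCC(=O)CC(=O)CC(=O)OC | intermediate
6 | 2,2'-methylenebis(benzene-1,3,5-triol) | Oc1cc(O)c(Cc2c(O)cc(O)cc2O)c(O)c1 | intermediate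
7 | butanenitrile | CCCC#N | starting material
8 | 1,1'-[methylenebis(2,4,6-trihydroxybenzene-3,1-diyl)]bis(butan-1-iminium) dichloride (not isolated) | CCCC(=[NH2+])c1c(O)cc(O)c(Cc2c(O)cc(O)c(C(=[NH2+])CCC)c2O)c1O.[Cl-].[Cl-] | intermediate
9 | 1-{3-[(3-butanoyl-2,4,6-trihydroxyphenyl)methyl]-2,4,6-trihydroxyphenyl}butan-1-one | CCCC(=O)c1c(O)cc(O)c(Cc2c(O)cc(O)c(C(=O)CCC)c2O)c1O | intermediate
10 | 1-[3-({3-butanoyl-5-[(dimethylamino)methyl]-2,4,6-trihydroxyphenyl}methyl)-5-[(dimethylamino)methyl]-2,4,6-trihydroxyphenyl]butan-1-one | CCCC(=O)c1c(O)c(CN(C)C)c(O)c(Cc2c(O)c(CN(C)C)c(O)c(C(=O)CCC)c2O)c1O | intermediate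
11 | phloroglucinol (benzene-1,3,5-triol) | Oc1cc(O)cc(O)c1 | starting material
12 | 1-(2,4,6-trihydroxyphenyl)butan-1-iminium chloride (not isolated) | CCCC(=[NH2+])c1c(O)cc(O)cc1O.[Cl-] | intermediate
13 | 1-(2,4,6-trihydroxyphenyl)butan-1-one | CCCC(=O)c1c(O)cc(O)cc1O | intermediate
14 | 2-butanoyl-3,5-dihydroxy-4,4-dimethylcyclohexa-2,5-dien-1-one (butyrylfilicinic acid) | CCCC(=O)C1=C(O)C(C)(C)C(O)=CC1=O | intermediate
15 | 2-butanoyl-6-{[3-butanoyl-5-({3-butanoyl-5-[(5-butanoyl-2,4-dihydroxy-3,3-dimethyl-6-oxocyclohexa-1,4-dien-1-yl)methyl]-2,4,6-trihydroxyphenyl}methyl)-2,4,6-trihydroxyphenyl]methyl}-3,5-dihydroxy-4,4-dimethylcyclohexa-2,5-dien-1-one | CCCC(=O)C1=C(O)C(C)(C)C(O)=C(Cc2c(O)c(Cc3c(O)c(CC4=C(O)C(C)(C)C(O)=C(C(=O)CCC)C4=O)c(O)c(C(=O)CCC)c3O)c(O)c(C(=O)CCC)c2O)C1=O | target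

**Step count**

Total: 7 steps. Longest linear sequence: 5 steps (steps 1, 2, 3, 4, 7); steps 5 and 6 make the side fragment 14.

**Steps most likely to fail**

Step 2 (key step). After the lactones are opened, the chain may cyclise by aldol addition between the two diketone units, or be cut by retro-Claisen methanolysis, faster than the Claisen closure; the second annulation may also lag behind the first. Fallback: the B–CH2–C core is assembled from a preformed arene instead of by annulation. Setting out from phloroglucinol 11, O-methylation (Me2SO4, K2CO3, acetone, reflux) should give 1,3,5-trimethoxybenzene F1. F1 in excess with paraformaldehyde and catalytic HCl in AcOH should give bis(2,4,6-trimethoxyphenyl)methane F2 by hydroxyalkylation and Friedel–Crafts alkylation, the excess of arene holding back higher oligomers. BBr3 in CH2Cl2 (−78 °C to rt) then cleaves the six methyl ethers, and the route is rejoined at 6.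

Step 7. Loss of dimethylamine from the zwitterionic core may be sluggish, and at the temperature then needed the methylene bridges may exchange by retro-Michael fragmentation, which would scramble the A–B and B–C links. Fallback: the roles of the partners are reversed. Setting out from 14, aminomethylation (aq. HCHO, Me2NH, EtOH, 0 °C) should give 2-butanoyl-6-[(dimethylamino)methyl]-3,5-dihydroxy-4,4-dimethylcyclohexa-2,5-dien-1-one F3. F3 (2.2 equiv), heated in dioxane with the core 9 taken before step 4, loses Me2NH to give the 6-methylene trione, which is attacked by the single free ring carbon of each ring of 9 (Friedel–Crafts-type Michael addition); the route is rejoined at 15.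

Step 1. The mono-enolate may add to the second ketone (intramolecular aldol) before it is silylated, and some internal enolate may form. Fallback: amine-free thermodynamic silylation, which uses the fact that the order of the two acylations does not change the ring that results. Setting out from 1, Me3SiCl, NaI and Et3N in MeCN should give (2Z,5Z)-2,6-bis(trimethylsilyloxy)hepta-2,5-diene F4. With 3 under the conditions of step 2, the internal carbons C3 and C5 are acylated first; the pot should pass through 5,5'-methylenebis(4-hydroxy-6-methyl-2H-pyran-2-one) F5 and, after Mg(OMe)2, through dimethyl 4,6-diacetyl-3,7-dioxononanedioate F6, in which the terminal CH3 groups close onto the esters. The route is rejoined at 6.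

**Further compounds**

F1 | step 2 | 1,3,5-trimethoxybenzene | COc1cc(OC)cc(OC)c1
F2 | step 2 | bis(2,4,6-trimethoxyphenyl)methane | COc1cc(OC)c(Cc2c(OC)cc(OC)cc2OC)c(OC)c1
F3 | step 7 | 2-butanoyl-6-[(dimethylamino)methyl]-3,5-dihydroxy-4,4-dimethylcyclohexa-2,5-dien-1-one | CCCC(=O)C1=C(O)C(C)(C)C(O)=C(CN(C)C)C1=O
F4 | step 1 | (2Z,5Z)-2,6-bis(trimethylsilyloxy)hepta-2,5-diene | C/C(O[Si](C)(C)C)=C/C/C=C(/C)O[Si](C)(C)C
F5 | step 1 | 5,5'-methylenebis(4-hydroxy-6-methyl-2H-pyran-2-one) | Cc1oc(=O)cc(O)c1Cc1c(O)cc(=O)oc1C
F6 | step 1 | dimethyl 4,6-diacetyl-3,7-dioxononanedioate (enolised, configuration at C4 and C6 not defined) | COC(=O)CC(=O)C(CC(C(C)=O)C(=O)CC(=O)OC)C(C)=O
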